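Disydonol C is two copies of one (S)-configured 2-(2-hydroxy-6-methylheptan-2-yl)phenol unit. They are joined from the benzylic CH2 on ring A to the carbon of ring B that lies para to the phenol oxygen and ortho to the CH2OH group. The route uses this pseudo-symmetry: one benzylic pinacol boronate is the nucleophilic half and, after oxidation and bromination para to the methoxy group, also the electrophilic half. A B-benzyl Suzuki–Miyaura coupling then forms the diarylmethane bond in one operation with the three alcohol groups unprotected. The tertiary carbinol is set once, by stereospecific lithiation–borylation of a secondary benzylic carbamate.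

Key step: step 8

Assumption: 1-(4-chloro-2-methoxyphenyl)ethanone, 4-methylpent-1-ene and bis(pinacolboryl)methane are taken as catalogue compounds. Both carbinol centres of the target are (S).

Step 1
Reactants: 1 1-(4-chloro-2-methoxyphenyl)ethanone
Product: 2 (R)-1-(4-chloro-2-methoxyphenyl)ethanol
Conditions: RuCl[(R,R)-TsDPEN](p-cymene) (1 mol%), HCO2H/Et3N (5:2), 40 °C
Reagents that add atoms: none
Why: Noyori asymmetric transfer hydrogenation of an aryl methyl ketone, in which the (R,R)-catalyst should deliver hydride to the face that gives the (R)-alcohol.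

Step 2
Reactants: 2 (R)-1-(4-chloro-2-methoxyphenyl)ethanol
Product: 3 (R)-1-(4-chloro-2-methoxyphenyl)ethyl N,N-diisopropylcarbamate
Conditions: iPr2NCOCl, Et3N, MeCN, reflux
Reagents that add atoms: N,N-diisopropylcarbamoyl chloride CC(C)N(C(C)C)C(Cl)=O
Why: O-carbamoylation of a secondary alcohol, which does not touch the C–O stereocentre and installs the directing and leaving group for step 4.

Step 3
Reactants: 4 4-methylpent-1-ene
Product: 5 4,4,5,5-tetramethyl-2-(4-methylpentyl)-1,3,2-dioxaborolane
Conditions: HBpin, [Ir(cod)Cl]2 (1.5 mol%), dppm (3 mol%), CH2Cl2, rt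
Reagents that add atoms: pinacolborane B1OC(C)(C)C(C)(C)O1
Why: Iridium-catalysed anti-Markovnikov hydroboration of a terminal alkene should give the primary pinacol boronate.

Step 4
Reactants: 3 (R)-1-(4-chloro-2-methoxyphenyl)ethyl N,N-diisopropylcarbamate; 5 4,4,5,5-tetramethyl-2-(4-methylpentyl)-1,3,2-dioxaborolane
Product: 7 (S)-2-(4-chloro-2-methoxyphenyl)-6-methylheptan-2-ol, via tertiary pinacol boronate 6 (not isolated)
Conditions: s-BuLi, Et2O, −78 °C; then 5; then MgBr2 in MeOH, −78 °C → rt; then NaOH, H2O2, THF, 0 °C → rt
Reagents that add atoms: hydrogen peroxide OO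
Why: Lithiation–borylation of a secondary benzylic carbamate, in which deprotonation and borylation occur with retention, the 1,2-metallate shift displaces the carbamate with inversion and the C–B oxidation occurs with retention, so the (R)-carbamate should give the (S)-tertiary alcohol, while the aryl chloride is inert to s-BuLi at −78 °C.

Step 5
Reactants: 7 (S)-2-(4-chloro-2-methoxyphenyl)-6-methylheptan-2-ol; 8 bis(pinacolboryl)methane (2 equiv)
Product: 9 (S)-2-[2-methoxy-4-(pinacolborylmethyl)phenyl]-6-methylheptan-2-ol
Conditions: Pd[P(t-Bu)3]2 (5 mol%), aq. KOH, 1,4-dioxane, 40 °C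
Reagents that add atoms: none
Why: Chemoselective Suzuki–Miyaura mono-arylation of a geminal diborylmethane, in which the second boryl group accelerates transmetalation so that the benzylic boronate product should not couple again under these conditions.

Step 6
Reactants: 9 (S)-2-[2-methoxy-4-(pinacolborylmethyl)phenyl]-6-methylheptan-2-ol (about half of the material)
Product: 10 (S)-2-[4-(hydroxymethyl)-2-methoxyphenyl]-6-methylheptan-2-ol
Conditions: H2O2, NaOH, THF/H2O, 0 °C
Reagents that add atoms: hydrogen peroxide OO
Why: Oxidation of a benzylic C–B bond to C–OH by the standard peroxide 1,2-shift, under basic conditions that leave the tertiary benzylic alcohol untouched.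

Step 7
Reactants: 10 (S)-2-[4-(hydroxymethyl)-2-methoxyphenyl]-6-methylheptan-2-ol
Product: 11 (S)-2-[5-bromo-4-(hydroxymethyl)-2-methoxyphenyl]-6-methylheptan-2-ol
Conditions: NBS, MeCN, 0 °C → rt, dark
Reagents that add atoms: N-bromosuccinimide O=C1CCC(=O)N1Br
Why: Electrophilic aromatic bromination, directed by the methoxy group to its open para position (the free ortho position is flanked by OMe and CH2OH), with a non-acidic reagent that should spare the tertiary alcohol.

Step 8
Reactants: 9 (S)-2-[2-methoxy-4-(pinacolborylmethyl)phenyl]-6-methylheptan-2-ol; 11 (S)-2-[5-bromo-4-(hydroxymethyl)-2-methoxyphenyl]-6-methylheptan-2-ol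
Product: 12 di-O-methyl disydonol C, (S)-2-[4-({5-[(S)-2-hydroxy-6-methylheptan-2-yl]-2-(hydroxymethyl)-4-methoxyphenyl}methyl)-2-methoxyphenyl]-6-methylheptan-2-ol
Conditions: Pd(OAc)2 (5 mol%), RuPhos (10 mol%), K3PO4, toluene/H2O (10:1), degassed, 90 °C
Reagents that add atoms: none
Why: Pd(0) should insert into the C–Br bond of 11, the base-activated primary benzylic boronate of 9 then transmetalates (it has no β-hydrogen, so β-hydride elimination is excluded), and reductive elimination forms the CH2–aryl bond. The closest known reaction type is the sp3–sp2 Suzuki–Miyaura coupling of benzylic boronic esters or trifluoroborates with aryl bromides. No ring is closed and no stereocentre is formed; the two (S)-carbinol centres are remote from the reacting atoms and are not ionised under these mildly basic conditions. The site of union is fixed by the bromine placed para to the methoxy group in step 7, so no regiochemical question arises in the coupling itself. The selectivity needed is cross-coupling over protodeboronation and homocoupling, which a bulky electron-rich biaryl phosphine, a slight excess of 9 and a phosphate base with little water should secure. The free primary and tertiary hydroxyl groups should be tolerated without protection.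

Step 9
Reactants: 12 di-O-methyl disydonol C
Product: 13 disydonol C
Conditions: NaSEt (excess), DMF, degassed, 130 °C; then aq. NH4Cl
Reagents that add atoms: none
Why: SN2 cleavage of both aryl methyl ethers by thiolate gives the phenoxides under basic conditions, in which the acid-labile tertiary benzylic alcohols cannot ionise and so should keep their configuration.

Compound list
1 | 1-(4-chloro-2-methoxyphenyl)ethanone | CC(=O)c1ccc(Cl)cc1OC | starting material
2 | (R)-1-(4-chloro-2-methoxyphenyl)ethanol | C[C@@H](O)c1ccc(Cl)cc1OC | intermediate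
3 | (R)-1-(4-chloro-2-methoxyphenyl)ethyl N,N-diisopropylcarbamate | C[C@@H](OC(=O)N(C(C)C)C(C)C)c1ccc(Cl)cc1OC | intermediate
4 | 4-methylpent-1-ene | C=CCC(C)C | starting material
5 | 4,4,5,5-tetramethyl-2-(4-methylpentyl)-1,3,2-dioxaborolane | CC(C)CCCB1OC(C)(C)C(C)(C)O1 | intermediate
6 | (R)-2-[2-(4-chloro-2-methoxyphenyl)-6-methylheptan-2-yl]-4,4,5,5-tetramethyl-1,3,2-dioxaborolane (not isolated) | CC(C)CCC[C@](C)(B1OC(C)(C)C(C)(C)O1)c1ccc(Cl)cc1OC | intermediate
7 | (S)-2-(4-chloro-2-methoxyphenyl)-6-methylheptan-2-ol | CC(C)CCC[C@](C)(O)c1ccc(Cl)cc1OC | intermediate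
8 | bis(pinacolboryl)methane, 2,2'-methylenebis(4,4,5,5-tetramethyl-1,3,2-dioxaborolane) | C(B1OC(C)(C)C(C)(C)O1)B1OC(C)(C)C(C)(C)O1 | starting material
9 | (S)-2-[2-methoxy-4-(pinacolborylmethyl)phenyl]-6-methylheptan-2-ol | CC(C)CCC[C@](C)(O)c1ccc(CB2OC(C)(C)C(C)(C)O2)cc1OC | intermediate
10 | (S)-2-[4-(hydroxymethyl)-2-methoxyphenyl]-6-methylheptan-2-ol | CC(C)CCC[C@](C)(O)c1ccc(CO)cc1OC | intermediate
11 | (S)-2-[5-bromo-4-(hydroxymethyl)-2-methoxyphenyl]-6-methylheptan-2-ol | CC(C)CCC[C@](C)(O)c1cc(Br)c(CO)cc1OC | intermediate
12 | di-O-methyl disydonol C | CC(C)CCC[C@](C)(O)c1ccc(Cc2cc([C@@](C)(O)CCCC(C)C)c(OC)cc2CO)cc1OC | intermediate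
13 | disydonol C | CC(C)CCC[C@](C)(O)c1ccc(Cc2cc([C@@](C)(O)CCCC(C)C)c(O)cc2CO)cc1O | target

Total step count: 9. Longest linear sequence: 8 steps (steps 1, 2, 4, 5, 6, 7, 8, 9).

Steps most likely to fail

Step 8. Oxidative addition into the electron-rich, ortho-substituted aryl bromide may be slow, so that protodeboronation or homocoupling of the benzylic boronate consumes the nucleophile first. The fallback reverses the polarity of the two partners and sets out from 10 and 11. The primary hydroxyl of 10 would be acylated selectively (ClCO2Me, pyridine, CH2Cl2, 0 °C) to give the benzylic methyl carbonate F1. Bromide 11 would be converted by Miyaura borylation (B2pin2, PdCl2(dppf), KOAc, dioxane, 80 °C) into the aryl pinacol boronate F2. A palladium-catalysed benzylic substitution of the carbonate by the arylboron reagent ([Pd(allyl)Cl]2, 1,5-bis(diphenylphosphino)pentane, K2CO3, DMF, 80 °C), in which the fast ionisation of the benzylic carbonate replaces the difficult oxidative addition, should return to the route at 12.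

Step 5. The benzylic boronate product may be arylated a second time, or the aryl chloride may react too slowly at the temperature at which the mono-selectivity holds. The fallback sets out from 7. A Suzuki–Miyaura hydroxymethylation with potassium acetoxymethyltrifluoroborate (Pd(OAc)2, RuPhos, Na2CO3, dioxane/H2O, 100 °C; the acetate is hydrolysed in the flask) should give 10 directly. Part of 10 would then be converted by an Appel reaction at the primary position (CBr4, PPh3, CH2Cl2, 0 °C) into the benzylic bromide F3. Palladium-catalysed borylation of F3 (B2pin2, Pd(PPh3)4, KOAc, dioxane, 80 °C) should return to the route at 9.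

Step 9. The double demethylation at high temperature may stop at the mono-ether or degrade the electron-rich bis-phenol. The fallback changes the phenol protecting group early and sets out from 7. Thiolate demethylation at this simple stage (NaSEt, DMF, 130 °C) would give (S)-5-chloro-2-(2-hydroxy-6-methylheptan-2-yl)phenol F4. Selective O-benzylation of the phenol (BnBr, K2CO3, acetone) would give the benzyl ether F5. The conditions of steps 5 to 8 would then be repeated in the benzyl series: coupling with 8 to the benzylic boronate F6, oxidation of part of it to the benzylic alcohol F7, bromination to the aryl bromide F8, and coupling of F6 with F8 to the bis-benzyl ether F9. Neutral hydrogenolysis of F9 (H2, 1 atm, Pd/C, EtOAc, rt, stopped at uptake of two equivalents) should return to the route at 13.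

Further compounds
F1 | step 8 | (S)-4-(2-hydroxy-6-methylheptan-2-yl)-3-methoxybenzyl methyl carbonate | CC(C)CCC[C@](C)(O)c1ccc(COC(=O)OC)cc1OC
F2 | step 8 | (S)-2-[4-(hydroxymethyl)-2-methoxy-5-(pinacolboryl)phenyl]-6-methylheptan-2-ol | CC(C)CCC[C@](C)(O)c1cc(B2OC(C)(C)C(C)(C)O2)c(CO)cc1OC
F3 | step 5 | (S)-2-[4-(bromomethyl)-2-methoxyphenyl]-6-methylheptan-2-ol | CC(C)CCC[C@](C)(O)c1ccc(CBr)cc1OC
F4 | step 9 | (S)-5-chloro-2-(2-hydroxy-6-methylheptan-2-yl)phenol | CC(C)CCC[C@](C)(O)c1ccc(Cl)cc1O
F5 | step 9 | (S)-2-[2-(benzyloxy)-4-chlorophenyl]-6-methylheptan-2-ol | CC(C)CCC[C@](C)(O)c1ccc(Cl)cc1OCc1ccccc1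
F6 | step 9 | (S)-2-[2-(benzyloxy)-4-(pinacolborylmethyl)phenyl]-6-methylheptan-2-ol | CC(C)CCC[C@](C)(O)c1ccc(CB2OC(C)(C)C(C)(C)O2)cc1OCc1ccccc1
F7 | step 9 | (S)-2-[2-(benzyloxy)-4-(hydroxymethyl)phenyl]-6-methylheptan-2-ol | CC(C)CCC[C@](C)(O)c1ccc(CO)cc1OCc1ccccc1
F8 | step 9 | (S)-2-[2-(benzyloxy)-5-bromo-4-(hydroxymethyl)phenyl]-6-methylheptan-2-ol | CC(C)CCC[C@](C)(O)c1cc(Br)c(CO)cc1OCc1ccccc1
F9 | step 9 | di-O-benzyl disydonol C | CC(C)CCC[C@](C)(O)c1ccc(Cc2cc([C@@](C)(O)CCCC(C)C)c(OCc3ccccc3)cc2CO)cc1OCc1ccccc1
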